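The plan rests on breaking the O1–C2 bond of ring C in unit 2, the apigenin half that carries the diaryl ether at C6. In ring A of that unit the acyl-bearing carbon C4a sits between two oxygenated carbons, C5 (free OH) and C8a (O1). The pyranone can therefore be opened with water and closed again through the other oxygen. One acid-mediated operation thus moves the aryloxy substituent from C8 to C6 and gives the target directly. The precursor is the unprotected 8-O-4' linked isomer. It is reached by para-selective persulfate hydroxylation of dibenzylapigenin at C8, fluoride displacement on a 5-O-benzyl-4'-fluoroflavone, and hydrogenolysis.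

Key step: step 7

Remark on numbering: unit 1 is the 5-hydroxy-7-methoxyflavone half and unit 2 is the apigenin half, each numbered as a simple flavone. The target has no stereocentre and no configured double bond.

Remark on design:
- The 5-OH of the fluoroflavone partner is carried as a benzyl ether through the ether-forming step. A 5-phenoxide would weaken the carbonyl acceptor that activates C4'–F and would compete as a nucleophile. The benzyl cap is removed in the same hydrogenolysis as the other two.
- The isomerisation is run in acid rather than base, which avoids aryl migration through a C7 phenoxide.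

Step 1
Reactants: 1 apigenin
Product: 2 7,4'-di-O-benzylapigenin
Conditions: BnBr (2.2 equiv), K2CO3 (2.5 equiv), DMF, rt to 40 °C
Reagents that add atoms: benzyl bromide, BrCc1ccccc1
Why: Williamson ether synthesis in which the acidic 7-OH and 4'-OH are alkylated while the 5-OH, held in a hydrogen bond to the C4 carbonyl, stays free under mild carbonate conditions.

Step 2
Reactants: 2 7,4'-di-O-benzylapigenin
Product: 4 7,4'-bis(benzyloxy)-5,8-dihydroxyflavone, via potassium flavon-8-yl sulfate 3 (not isolated)
Conditions: K2S2O8 (1.2 equiv), aq KOH, pyridine, 10–20 °C, 24 h; HCl to pH 4–5, unreacted 2 filtered off; then dilute aq HCl, 85 °C, under nitrogen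
Reagents that add atoms: potassium peroxodisulfate, [K+].[K+].[O-]S(=O)(=O)OOS(=O)(=O)[O-]
Why: Elbs persulfate oxidation, in which the C5 phenolate (the only free phenol) attacks the peroxide O–O bond through its para carbon C8 rather than the ortho carbon C6, and the aryl sulfate 3 is then hydrolysed by dilute acid that leaves the benzyl ethers alone.

Step 3
Reactants: 5 2',6'-dihydroxy-4'-methoxyacetophenone; 6 4-fluorobenzoyl chloride
Product: 8 4'-fluoro-5-hydroxy-7-methoxyflavone, via fluorinated 1,3-diketone 7 (not isolated)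
Conditions: LiN(SiMe3)2 (4.2 equiv), THF, −78 to −10 °C; 6 (1.0 equiv), −78 °C to rt; aq HCl quench; crude 7, AcOH, cat. H2SO4, 100 °C
Reagents that add atoms: none
Why: Claisen-type C-acylation of the lithium trianion of 5 (any O-aroylated material reaches the same diketone by a Baker–Venkataraman acyl shift under the excess base) followed by acid cyclodehydration, which can give only one flavone because the two ortho hydroxyls of 7 are equivalent.

Step 4
Reactants: 8 4'-fluoro-5-hydroxy-7-methoxyflavone
Product: 9 5-benzyloxy-4'-fluoro-7-methoxyflavone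
Conditions: BnBr (1.5 equiv), K2CO3 (3 equiv), DMF, 70 °C
Reagents that add atoms: benzyl bromide, BrCc1ccccc1
Why: Williamson ether synthesis under forcing carbonate conditions overcomes the chelation of the 5-OH, and the cap keeps a 5-phenoxide from feeding electron density into the C4 carbonyl or acting as a rival nucleophile in step 5.

Step 5
Reactants: 4 7,4'-bis(benzyloxy)-5,8-dihydroxyflavone; 9 5-benzyloxy-4'-fluoro-7-methoxyflavone
Product: 10 8-linked tri-O-benzyl biflavone (7-benzyloxy-2-(4-benzyloxyphenyl)-8-{4-[5-benzyloxy-7-methoxy-4-oxo-4H-chromen-2-yl]phenoxy}-5-hydroxy-4H-chromen-4-one)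
Conditions: Cs2CO3 (1.2 equiv), dry degassed DMSO, 110 °C, under argon
Reagents that add atoms: none
Why: Nucleophilic aromatic substitution by addition–elimination, in which the unchelated and more acidic 8-OH of 4 supplies the reacting phenoxide, attack at C4' of 9 places the charge of the Meisenheimer adduct on the C4 carbonyl oxygen through C1', C2 and C3, and the 7-O-benzyl group beside the new ether blocks any Smiles-type aryl migration.

Step 6
Reactants: 10 8-linked tri-O-benzyl biflavone
Product: 11 8-linked isomer of neocryptomerin (5,7-dihydroxy-8-{4-[5-hydroxy-7-methoxy-4-oxo-4H-chromen-2-yl]phenoxy}-2-(4-hydroxyphenyl)-4H-chromen-4-one)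
Conditions: H2 (1 atm), 10% Pd/C, THF–MeOH, rt, stopped after uptake of three equivalents
Reagents that add atoms: none
Why: Catalytic hydrogenolysis cleaves the three benzylic C–O bonds at ambient pressure, conditions under which the diaryl ether, the methyl ether and the conjugated C2=C3 bonds of flavones are normally untouched.

Step 7
Reactants: 11 8-linked isomer of neocryptomerin
Product: 13 neocryptomerin (6-aryloxy isomer), via ring-opened 1,3-diketone 12 (not isolated)
Conditions: conc. HCl–AcOH–H2O (1:2:1), reflux (about 105 °C), under argon, followed by HPLC until the composition no longer changes; Sephadex LH-20 (MeOH) or reversed-phase HPLC; recovered 11 resubmitted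
Reagents that add atoms: none
Why: Wessely–Moser rearrangement: protonation of the C4 carbonyl of unit 2 gives a 4-hydroxyflavylium-type cation, water adds at C2, and the hemiketal collapses with O1–C2 cleavage to the 1,3-diketone 12, whose ring A carries free hydroxyls on both carbons next to the acyl-bearing carbon. After rotation about the aryl–C4 bond the hydroxyl that was the 5-OH adds to the aroyl carbonyl in a 6-exo-trig closure, and loss of the water taken up earlier restores the pyranone, so the new O1–C2 bond and ring C form while the aryloxy carbon becomes C6. The closest known cases are the acid-induced drift of 5,7,8-trioxygenated flavones to their 5,6,7 isomers and the equilibration of 8-C- and 6-C-glycosylflavones in hot mineral acid. No stereocentre is created. The selectivity needed is positional and thermodynamic: every event is reversible, and the 6-aryloxy isomer should be the sink, in line with that general drift, because the aryloxy group exchanges the congested site next to O1 for one between two hydroxyls. Unit 1 can open in the same way but its opened ring A is symmetric, so reclosure returns the same flavone; chloride in aqueous acid is too weak a nucleophile to cleave the 7-methyl ether, and acid is preferred to base because a C7 phenoxide could set off a Smiles migration of the activated aryl group.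

Compound list
1 | apigenin | O=c1cc(-c2ccc(O)cc2)oc2cc(O)cc(O)c12 | starting material
2 | 7,4'-di-O-benzylapigenin (7,4'-bis(benzyloxy)-5-hydroxyflavone) | O=c1cc(-c2ccc(OCc3ccccc3)cc2)oc2cc(OCc3ccccc3)cc(O)c12 | intermediate
3 | potassium 7-benzyloxy-2-(4-benzyloxyphenyl)-5-hydroxy-4-oxo-4H-chromen-8-yl sulfate | O=c1cc(-c2ccc(OCc3ccccc3)cc2)oc2c(OS(=O)(=O)[O-])c(OCc3ccccc3)cc(O)c12.[K+] | intermediate
4 | 7,4'-bis(benzyloxy)-5,8-dihydroxyflavone | O=c1cc(-c2ccc(OCc3ccccc3)cc2)oc2c(O)c(OCc3ccccc3)cc(O)c12 | intermediate
5 | 2',6'-dihydroxy-4'-methoxyacetophenone | COc1cc(O)c(C(C)=O)c(O)c1 | starting material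
6 | 4-fluorobenzoyl chloride | O=C(Cl)c1ccc(F)cc1 | starting material
7 | 1-(2,6-dihydroxy-4-methoxyphenyl)-3-(4-fluorophenyl)propane-1,3-dione | COc1cc(O)c(C(=O)CC(=O)c2ccc(F)cc2)c(O)c1 | intermediate
8 | 4'-fluoro-5-hydroxy-7-methoxyflavone | COc1cc(O)c2c(=O)cc(-c3ccc(F)cc3)oc2c1 | intermediate
9 | 5-benzyloxy-4'-fluoro-7-methoxyflavone | COc1cc(OCc2ccccc2)c2c(=O)cc(-c3ccc(F)cc3)oc2c1 | intermediate
10 | 8-linked tri-O-benzyl biflavone | COc1cc(OCc2ccccc2)c3c(=O)cc(oc3c1)-c4ccc(cc4)Oc5c(OCc6ccccc6)cc(O)c7c(=O)cc(oc57)-c8ccc(OCc9ccccc9)cc8 | intermediate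
11 | 8-linked isomer of neocryptomerin | COc1cc(O)c2c(=O)cc(oc2c1)-c3ccc(cc3)Oc4c(O)cc(O)c5c(=O)cc(oc45)-c6ccc(O)cc6 | intermediate
12 | 1-(4-hydroxyphenyl)-3-(2,4,6-trihydroxy-3-{4-[5-hydroxy-7-methoxy-4-oxo-4H-chromen-2-yl]phenoxy}phenyl)propane-1,3-dione | COc1cc(O)c2c(=O)cc(oc2c1)-c1ccc(cc1)Oc1c(O)cc(O)c(C(=O)CC(=O)c2ccc(O)cc2)c1O | intermediate
13 | neocryptomerin | COc1cc(O)c2c(=O)cc(-c3ccc(Oc4c(O)cc5oc(-c6ccc(O)cc6)cc(=O)c5c4O)cc3)oc2c1 | target

Total step count: 7. Longest linear sequence: 5 steps (1, 2, 5, 6, 7; the branch 3, 4, 5, 6, 7 is equally long).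

Steps most likely to fail

Step 7. Ring opening may be too slow at a temperature that the methyl ether tolerates, or the equilibration may stall with much 8-linked material left.
- Fallback, from 4 and 9, back at 13: the oxygen shift is done on the monomer. No methyl ether is present there, so hot hydriodic acid, the classical medium for this isomerisation, can be used.
- Heating 4 with 57% HI in phenol at 130–140 °C should strip both benzyl groups and carry the 5,7,8-trihydroxy pattern over to the 5,6,7 pattern of scutellarein F1.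
- BnBr (2 equiv) and K2CO3 in acetone cap the two most acidic hydroxyls to give 7,4'-di-O-benzylscutellarein F2.
- The unchelated 6-phenoxide of F2 displaces fluoride from 9 (Cs2CO3, DMSO) to give the 6-linked tri-O-benzyl biflavone F3. Hydrogenolysis over Pd/C then gives 13.

Step 5. Fluoride displacement may be sluggish because C4' is activated only through a vinylogous carbonyl. At the temperature needed, oxidation of the hydroquinone-type phenoxide can compete.
- Fallback, from 4 and 5, back at 10: the ether is made on a much stronger acceptor and unit 1 is then grown on it.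
- Compound 4 and 4-fluorobenzaldehyde (K2CO3, DMF, 90 °C) give the 8-(4-formylphenoxy)flavone F4.
- Mono-benzylation of 5 (BnBr 1 equiv, K2CO3, acetone) gives 2'-benzyloxy-6'-hydroxy-4'-methoxyacetophenone F5.
- Claisen–Schmidt condensation of the two (KOH, EtOH–THF, rt) gives the (E)-chalcone F6. Oxidative cyclisation with catalytic I2 in DMSO at 120 °C closes ring C of unit 1 and gives 10.

Step 2. Poor solubility of the chelated phenolate and competing over-oxidation may keep conversion low.
- Fallback, from 2 and 9, back at 11: the C8 oxygen is brought in by halogenation, borylation and oxidation.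
- Benzylation of the 5-OH of 2 (BnBr, K2CO3, DMF, 70 °C) gives 5,7,4'-tri-O-benzylapigenin F7.
- With all three oxygens alkylated, electrophilic iodination (NIS, cat. TFA, MeCN) is directed to C8 and gives the 8-iodoflavone F8.
- Miyaura borylation (B2pin2, PdCl2(dppf), KOAc, dioxane, 90 °C) gives the 8-pinacolboronate F9. Aqueous H2O2–NaHCO3 in THF oxidises it to 5,7,4'-tris(benzyloxy)-8-hydroxyflavone F10.
- Fluoride displacement on 9 as in step 5 gives the 8-linked tetra-O-benzyl biflavone F11. Hydrogenolysis removes all four benzyl groups to give 11.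

Further compounds
F1 | step 7 | scutellarein (5,6,7,4'-tetrahydroxyflavone) | O=c1cc(-c2ccc(O)cc2)oc2cc(O)c(O)c(O)c12
F2 | step 7 | 7,4'-di-O-benzylscutellarein (7,4'-bis(benzyloxy)-5,6-dihydroxyflavone) | O=c1cc(-c2ccc(OCc3ccccc3)cc2)oc2cc(OCc3ccccc3)c(O)c(O)c12
F3 | step 7 | 6-linked tri-O-benzyl biflavone | COc1cc(OCc2ccccc2)c3c(=O)cc(oc3c1)-c4ccc(cc4)Oc5c(OCc6ccccc6)cc7oc(-c8ccc(OCc9ccccc9)cc8)cc(=O)c7c5O
F4 | step 5 | 4-{[7-benzyloxy-2-(4-benzyloxyphenyl)-5-hydroxy-4-oxo-4H-chromen-8-yl]oxy}benzaldehyde | O=Cc1ccc(cc1)Oc1c(OCc2ccccc2)cc(O)c2c(=O)cc(oc12)-c1ccc(OCc2ccccc2)cc1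
F5 | step 5 | 2'-benzyloxy-6'-hydroxy-4'-methoxyacetophenone | COc1cc(O)c(C(C)=O)c(OCc2ccccc2)c1
F6 | step 5 | (E)-chalcone from F4 and F5 | COc1cc(O)c(C(=O)/C=C/c2ccc(cc2)Oc2c(OCc3ccccc3)cc(O)c3c(=O)cc(oc23)-c2ccc(OCc3ccccc3)cc2)c(OCc2ccccc2)c1
F7 | step 2 | 5,7,4'-tri-O-benzylapigenin | O=c1cc(-c2ccc(OCc3ccccc3)cc2)oc2cc(OCc3ccccc3)cc(OCc3ccccc3)c12
F8 | step 2 | 5,7,4'-tris(benzyloxy)-8-iodoflavone | O=c1cc(-c2ccc(OCc3ccccc3)cc2)oc2c(I)c(OCc3ccccc3)cc(OCc3ccccc3)c12
F9 | step 2 | 5,7,4'-tris(benzyloxy)-8-(4,4,5,5-tetramethyl-1,3,2-dioxaborolan-2-yl)flavone | O=c1cc(-c2ccc(OCc3ccccc3)cc2)oc2c(B3OC(C)(C)C(C)(C)O3)c(OCc3ccccc3)cc(OCc3ccccc3)c12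
F10 | step 2 | 5,7,4'-tris(benzyloxy)-8-hydroxyflavone | O=c1cc(-c2ccc(OCc3ccccc3)cc2)oc2c(O)c(OCc3ccccc3)cc(OCc3ccccc3)c12
F11 | step 2 | 8-linked tetra-O-benzyl biflavone | COc1cc(OCc2ccccc2)c3c(=O)cc(oc3c1)-c4ccc(cc4)Oc5c(OCc6ccccc6)cc(OCc6ccccc6)c7c(=O)cc(oc57)-c8ccc(OCc9ccccc9)cc8
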